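**Plan**
Late cuts: C8'–C9' (Negishi) and O–C3' (anti iodolactonisation of a cis alkynoic acid) open lactone B; C1 (CO insertion) and C3a–C7a (Claisen) open lactone A and ring A; C6'=C7' (metathesis) opens ring B.
Core cut: the cyclobutane is opened across C6–C7 and C3a'–C7a', that is to the head-to-head alkene pair C7=C3a' and C6=C7a', not to the two ring alkenes of the monomers.
Enabling feature: C7 carries the carboxyl carbon C7a, C3a' carries the acyl-level carbon C3' and C7a' carries C1'; C7a–C7=C3a'–C3' is therefore a 4-substituted butenolide acetal, and one oxygen between C3' and C1' makes the two alkenes a 1,6-diene that closes five-ring first.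
Forward order: butenolide acetal 11 (three fragments) → cyclobutane with a temporary oxolane and lactone (step 8) → ring B → unmasking to ester, alkyne and alcohol → ring A → lactone A → lactone B.
Stereochemistry: the acetal carbon C3' (S, Pd-catalysed dynamic kinetic asymmetric etherification) relays to C3a', C7a' and C6 in step 8 and is then destroyed; C7 comes from thermodynamic cis fusion in step 11; the Z-butylidene from enol lactonisation, the E-butylidene from anti iodolactonisation and retentive coupling.

Key step: step 8

Remark: locants follow ligustilide numbering (unprimed half: butenolide with ring A; primed half: saturated lactone with ring B); face b of the cyclobutane carries C4' and C7', face a carries C1' and C3'; the target is taken as drawn (3Z, 3'E).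

**Route**

Step 1
Reactants: 1 hex-5-enal; 2 glyoxylic acid monohydrate
Product: 3 4-(but-3-en-1-yl)-5-hydroxyfuran-2(5H)-one (racemic lactol)
Conditions: morpholine hydrochloride, 1,4-dioxane/H2O, reflux
Reagents that add atoms: none
Why: Amine-salt-mediated aldol condensation of the enolisable aldehyde with glyoxylic acid followed by lactol closure is the standard entry to 4-alkyl-5-hydroxybutenolides; the lactol carbon is racemic and labile, so no target stereocenter is set.

Step 2
Reactants: 3 4-(but-3-en-1-yl)-5-hydroxyfuran-2(5H)-one
Product: 4 tert-butyl 3-(but-3-en-1-yl)-5-oxo-2,5-dihydrofuran-2-yl carbonate (racemic)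
Conditions: Boc2O, Et3N, DMAP (cat.), CH2Cl2, 0 °C
Reagents that add atoms: di-tert-butyl dicarbonate, CC(C)(C)OC(=O)OC(=O)OC(C)(C)C
Why: O-acylation of the lactol hydroxyl (carbonate formation) gives the ionisable allylic carbonate needed for π-allyl chemistry, the acetal carbon staying racemic.

Step 3
Reactants: 5 oxan-2-one (δ-valerolactone)
Product: 6 9-hydroxynonan-5-one
Conditions: n-BuLi, THF, −78 °C; aq. NH4Cl
Reagents that add atoms: n-butyllithium, [Li]CCCC
Why: Mono-addition of an organolithium to a lactone should stop at the ketone level because the tetrahedral lithium lactolate persists at low temperature until the quench.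

Step 4
Reactants: 6 9-hydroxynonan-5-one
Product: 7 5-oxononanal
Conditions: TEMPO (cat.), PhI(OAc)2, CH2Cl2, rt
Reagents that add atoms: none
Why: Oxoammonium (TEMPO) oxidation is selective for the primary alcohol and stops at the aldehyde in the absence of water.

Step 5
Reactants: 7 5-oxononanal; 8 1,4-dibromobut-2-yne
Product: 9 9-hydroxy-10-methylidenedodec-11-en-5-one (racemic)
Conditions: In powder, THF/H2O, rt
Reagents that add atoms: none
Why: The indium-mediated Barbier-type buta-1,3-dien-2-ylation in water is chemoselective for the aldehyde over the ketone and installs the 2-substituted butadiene; the racemic carbinol center is erased in step 6.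

Step 6
Reactants: 9 9-hydroxy-10-methylidenedodec-11-en-5-one
Product: 10 10-(hydroxymethyl)dodeca-9,11-dien-5-one (E/Z mixture)
Conditions: Ph3SiOReO3 (2 mol %), Et2O, 0 °C
Reagents that add atoms: none
Why: Oxorhenium-catalysed 1,3-transposition of the allylic alcohol ([3,3] shift of a perrhenate ester) should move oxygen to the primary terminus because the trisubstituted, still conjugated alkene is the thermodynamic sink; the E/Z ratio is irrelevant because step 8 passes through a radical at that carbon.

Step 7
Reactants: 4 tert-butyl 3-(but-3-en-1-yl)-5-oxo-2,5-dihydrofuran-2-yl carbonate; 10 10-(hydroxymethyl)dodeca-9,11-dien-5-one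
Product: 11 (5S)-4-(but-3-en-1-yl)-5-[(2-ethenyl-7-oxoundec-2-en-1-yl)oxy]furan-2(5H)-one
Conditions: Pd2(dba)3·CHCl3 (2.5 mol %), (1R,2R)-N,N'-bis[2-(diphenylphosphino)benzoyl]cyclohexane-1,2-diamine (DACH-phenyl Trost ligand, 7.5 mol %), Bu4NCl (30 mol %), CH2Cl2, 0 °C to rt
Reagents that add atoms: none
Why: Pd-catalysed dynamic kinetic asymmetric allylic etherification: both enantiomers of 4 ionise to π-allyl complexes that equilibrate with chloride assistance, and the chiral ligand directs the alkoxide (freed by the tert-butoxide leaving group) to set the acetal carbon as S; the (R,R) ligand is proposed and its antipode would be used should the sense of induction be opposite.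

Step 8
Reactants: 11 (5S)-4-(but-3-en-1-yl)-5-[(2-ethenyl-7-oxoundec-2-en-1-yl)oxy]furan-2(5H)-one
Product: 12 tricyclic lactone acetal (cyclobutane cis-fused to the γ-lactone and to an oxolane; C6 chain on face b)
Conditions: [Ir(dF(CF3)ppy)2(dtbbpy)]PF6 (1 mol %), degassed MeCN (0.01 M), blue LEDs (450 nm), rt
Reagents that add atoms: none
Why: The iridium sensitiser (triplet energy about 60 kcal/mol) transfers energy only to the 1,3-diene of 11, whose triplet (allyl radical plus C6 radical) adds through its tertiary allyl terminus C7a' to the butenolide β-carbon C3a', after which the α-acyl radical at C7 and the C6 radical recombine, so that the C3a'–C7a' and C6–C7 bonds form in one operation. The closest known reactions are visible-light triplet-sensitised intramolecular diene–alkene [2+2] cycloadditions and the intramolecular [2+2] photocycloadditions of 5-alkenyloxy-2(5H)-furanones. The oxolane closes by 5-exo-trig radical addition (rule of five) and the cyclobutane by 1,4-biradical recombination. C3a' and C7a' are set cis by the ring fusion and in the absolute sense by the S acetal carbon, whose oxygen tether reaches only one face of the butenolide; C7 is held cis to C3a' by the lactone (it is corrected in step 11), and the C6 chain should take face b, away from the pocket formed by the lactone and oxolane rings. The step needs chemoselective excitation (butenolide, ketone and butenyl alkene lie above the sensitiser's triplet energy, which also shuts off the crossed butenolide–butenyl pathway and Norrish cleavage) and straight rather than crossed closure, secured by the three-atom C3'–O–C1' tether and by acyl stabilisation of the C7 radical.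

Step 9
Reactants: 12 tricyclic lactone acetal
Product: 13 tetracyclic lactone acetal (ring B closed as cyclohexene C6'=C7')
Conditions: second-generation Grubbs catalyst (5 mol %), CH2Cl2, 40 °C
Reagents that add atoms: none
Why: Ring-closing metathesis of the cis-disposed vinyl (C7a') and but-3-enyl (C3a') groups closes ring B with the double bond next to C7a' and expels ethene, without touching any stereocenter.

Step 10
Reactants: 13 tetracyclic lactone acetal
Product: 15 methyl ester alkynol (ester on face a), via lactol methyl ester 14 (not isolated)
Conditions: K2CO3, dimethyl (1-diazo-2-oxopropyl)phosphonate, MeOH, 0 °C to rt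
Reagents that add atoms: methanol, CO; dimethyl (1-diazo-2-oxopropyl)phosphonate, COP(=O)(OC)C(=[N+]=[N-])C(C)=O
Why: Methoxide opens the acyloxy acetal (pseudo-ester) to the methyl ester and the lactol, whose open hydroxy aldehyde form undergoes Ohira–Bestmann (Seyferth–Gilbert) homologation to the terminal alkyne in the same pot, so the temporary lactone and oxolane are removed at once while the quaternary centers are untouched and C7 stays as formed.

Step 11
Reactants: 15 methyl ester alkynol
Product: 17 enolised β-diketone with ring A closed (cis-syn-cis 6-4-6 core), via C7-epimeric ester 16 (not isolated)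
Conditions: KOtBu (3.5 equiv), THF, 0 °C to rt; aq. NH4Cl
Reagents that add atoms: none
Why: Intramolecular Claisen (Dieckmann-type) acylation of the ketone enolate at C3a by the ester closes ring A, six being the only accessible ring size, while the ester-bearing C7 epimerises under the alkoxide conditions and only the face-b epimer can close cis, the cis-fused β-diketone enolate being the thermodynamic sink that sets C7.

Step 12
Reactants: 17 enolised β-diketone
Product: 18 ring-enol triflate (C7a–OTf)
Conditions: PhNTf2, Et3N, DMAP (cat.), CH2Cl2, 0 °C to rt
Reagents that add atoms: N-phenylbis(trifluoromethanesulfonimide), O=S(=O)(N(c1ccccc1)S(=O)(=O)C(F)(F)F)C(F)(F)F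
Why: The acidic β-diketone is O-sulfonylated chemoselectively (enol triflate formation) on the ring oxygen to give the endocyclic tetrasubstituted enol triflate, while the primary alcohol and the alkyne do not react with the triflimide under amine base.

Step 13
Reactants: 18 ring-enol triflate
Product: 19 lactone A alkynol ((Z)-3-butylidene butenolide on ring A)
Conditions: PdCl2(PPh3)2 (5 mol %), CO (1 atm), Et3N, MeCN, 45 °C
Reagents that add atoms: carbon monoxide, [C-]#[O+]
Why: Pd-catalysed carbonylative lactonisation (oxidative addition into the vinyl triflate, CO insertion, 5-exo O-acylation by the neighbouring ketone enol) closes lactone A with the butylidene Z, the enol geometry that keeps propyl away from the ring CH2; copper-free conditions and the fast intramolecular trapping should keep the alkyne and the alcohol out of the cycle.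

Step 14
Reactants: 19 lactone A alkynol
Product: 21 alkynoic acid, via aldehyde 20 (not isolated)
Conditions: TEMPO (cat.), PhI(OAc)2, MeCN/H2O, rt
Reagents that add atoms: water, O
Why: Oxoammonium (TEMPO) oxidation in the presence of water takes the neopentyl primary alcohol through the aldehyde hydrate to the acid without touching the alkenes, the alkyne or the enol lactone.

Step 15
Reactants: 21 alkynoic acid
Product: 22 (E)-iodomethylene lactone
Conditions: I2, NaHCO3, MeCN, 0 °C, dark
Reagents that add atoms: iodine, II
Why: Iodolactonisation adds carboxylate oxygen and iodine anti across the cis-disposed alkyne in the 5-exo-dig mode, which is geometrically favoured over 4-exo or 5-endo attack on the ring B alkene, and so places iodine trans to the ring oxygen (E).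

Step 16
Reactants: 22 (E)-iodomethylene lactone
Product: 23 target CNP0371639.1
Conditions: n-PrZnBr, PdCl2(dppf) (5 mol %), THF, rt
Reagents that add atoms: n-propylzinc bromide, CCC[Zn]Br
Why: Negishi sp2–sp3 cross-coupling proceeds with retention at the vinyl iodide, so propyl ends trans to the ring oxygen (E) as required, and the neutral organozinc leaves both enol lactones intact.

**Compound list**
1 | hex-5-enal | C=CCCCC=O | starting material
2 | glyoxylic acid monohydrate | OC(O)C(=O)O | starting material
3 | 4-(but-3-en-1-yl)-5-hydroxyfuran-2(5H)-one (racemic) | OC1OC(=O)C=C1CCC=C | intermediate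
4 | tert-butyl 3-(but-3-en-1-yl)-5-oxo-2,5-dihydrofuran-2-yl carbonate (racemic) | CC(C)(C)OC(=O)OC1OC(=O)C=C1CCC=C | intermediate
5 | oxan-2-one (δ-valerolactone) | O=C1CCCCO1 | starting material
6 | 9-hydroxynonan-5-one | CCCCC(=O)CCCCO | intermediate
7 | 5-oxononanal | CCCCC(=O)CCCC=O | intermediate
8 | 1,4-dibromobut-2-yne | BrCC#CCBr | starting material
9 | 9-hydroxy-10-methylidenedodec-11-en-5-one (racemic) | CCCCC(=O)CCCC(O)C(=C)C=C | intermediate
10 | 10-(hydroxymethyl)dodeca-9,11-dien-5-one (E/Z mixture at C9=C10) | CCCCC(=O)CCCC=C(CO)C=C | intermediate
11 | (5S)-4-(but-3-en-1-yl)-5-[(2-ethenyl-7-oxoundec-2-en-1-yl)oxy]furan-2(5H)-one (E/Z mixture in the side chain) | C=CCCC1=CC(=O)O[C@@H]1OCC(C=C)=CCCCC(=O)CCCC | intermediate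
12 | tricyclic lactone acetal: cyclobutane (C6, C7, C3a', C7a') cis-fused to the γ-lactone across C7–C3a' and to the oxolane across C3a'–C7a'; 4-oxooctyl on C6, vinyl on C7a' and but-3-enyl on C3a' on face b; acetal carbon S | CCCCC(=O)CCC[C@H]1[C@@H]2C(=O)O[C@@H]3OC[C@@]1(C=C)[C@]23CCC=C | intermediate
13 | tetracyclic lactone acetal: as 12 with ring B (cyclohexene, C6'=C7') closed across C3a' and C7a' | CCCCC(=O)CCC[C@H]1[C@@H]2C(=O)O[C@@H]3OC[C@]14C=CCC[C@@]234 | intermediate
14 | lactol methyl ester: C7 methyl ester on face a; oxolane lactol (anomeric mixture) on face a | CCCCC(=O)CCC[C@H]1[C@H](C(=O)OC)[C@@]23CCC=C[C@@]12COC3O | intermediate (not isolated)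
15 | methyl 6-ethynyl-1-(hydroxymethyl)-8-(4-oxooctyl)bicyclo[4.2.0]oct-2-ene-7-carboxylate; ester, ethynyl and CH2OH on face a, 4-oxooctyl on face b | CCCCC(=O)CCC[C@H]1[C@H](C(=O)OC)[C@@]2(C#C)CCC=C[C@@]12CO | intermediate
16 | C7 epimer of 15 (ester on face b, cis to the 4-oxooctyl chain) | CCCCC(=O)CCC[C@H]1[C@@H](C(=O)OC)[C@@]2(C#C)CCC=C[C@@]12CO | intermediate (not isolated)
17 | enolised β-diketone: ring A closed cis on face b (C7a enol, pentanoyl on C3a); ethynyl on C3a' and CH2OH on C7a' on face a | CCCCC(=O)C1=C(O)[C@@H]2[C@H](CC1)[C@]3(CO)C=CCC[C@]23C#C | intermediate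
18 | ring-enol triflate of 17 (C7a–OTf, pentanoyl on C3a) | CCCCC(=O)C1=C(OS(=O)(=O)C(F)(F)F)[C@@H]2[C@H](CC1)[C@]3(CO)C=CCC[C@]23C#C | intermediate
19 | lactone A alkynol: (Z)-3-butylidene butenolide fused to ring A; ethynyl on C3a' and CH2OH on C7a' | CCC/C=C1\OC(=O)C2=C1CC[C@H]1[C@@H]2[C@@]2(C#C)CCC=C[C@@]12CO | intermediate
20 | aldehyde corresponding to 19 (C1' formyl) | CCC/C=C1\OC(=O)C2=C1CC[C@H]1[C@@H]2[C@@]2(C#C)CCC=C[C@@]12C=O | intermediate (not isolated)
21 | alkynoic acid (C1' carboxylic acid cis to the ethynyl group) | CCC/C=C1\OC(=O)C2=C1CC[C@H]1[C@@H]2[C@@]2(C#C)CCC=C[C@@]12C(=O)O | intermediate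
22 | (E)-iodomethylene lactone (lactone B closed, iodine trans to the ring oxygen) | CCC/C=C1\OC(=O)C2=C1CC[C@H]1[C@@H]2[C@@]23CCC=C[C@@]12C(=O)O/C3=C/I | intermediate
23 | CNP0371639.1 ((3Z,3'E) cyclobutane dimer) | CCC/C=C1\OC(=O)C2=C1CC[C@H]1[C@@H]2[C@@]23CCC=C[C@@]12C(=O)O/C3=C/CCC | target

**Count and risks**
Total steps: 16. Longest linear sequence: 14 steps (5 to 23, steps 3 to 16).

Step 8: the biradical closure may leak into the crossed mode (first bond to C7 instead of C3a'), may place the C6 chain on face a, or the diene may only cycle between its E and Z forms. Fallback: from 11, ring-closing metathesis is run first (second-generation Grubbs catalyst, CH2Cl2, high dilution) to give the nine-membered cyclic acetal F1, whose ring holds C3a' over C7a'; the same sensitised irradiation then becomes a transannular [2+2] cycloaddition that can close only in the straight sense and gives 13 directly, so the route is rejoined at 13.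

Step 11: epimerisation at C7 may be slower than interception of the ester by the neighbouring alkoxide or addition of that alkoxide to the alkyne, so that ring closure stalls. Fallback: from 13, the basic methanolysis is followed not by homologation but by acidification (camphorsulfonic acid, trimethyl orthoformate, MeOH), which gives the methyl ester methyl acetal F2 with the alcohol and the aldehyde locked together. Claisen closure with KOtBu then gives the acetal β-diketone F3 with no free alkoxide or alkyne present. Aqueous acetic acid liberates the lactol β-diketone F4, and Ohira–Bestmann homologation of the lactol (the β-diketone resting as its enolate) rejoins the route at 17.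

Step 7: an aliphatic alkoxide may attack the equilibrating π-allyl complexes with poor enantiocontrol, or a racemic background path may compete. Fallback: from 3, lipase-catalysed dynamic kinetic acetylation (vinyl acetate, immobilised Pseudomonas lipase, the lactol racemising through its open form) gives the (S)-acetate F5; substitution with 10 under achiral zerovalent palladium catalysis (Pd(PPh3)4), which proceeds with net retention by double inversion, rejoins the route at 11.

**Further compounds**
F1 | step 8 | nine-membered cyclic acetal (ring: C3a', C4', C5', C6'=C7' (Z), C7a', C1', O, C3'; exocyclic C7a'=C6 alkylidene; butenolide fused at C3a'–C3') | CCCCC(=O)CCCC=C1CO[C@H]2OC(=O)C=C2CC/C=C\1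
F2 | step 11 | methyl ester methyl acetal (14 with the lactol as its methyl acetal) | CCCCC(=O)CCC[C@H]1[C@H](C(=O)OC)[C@@]23CCC=C[C@@]12COC3OC
F3 | step 11 | acetal β-diketone (ring A closed, oxolane methyl acetal intact) | CCCCC(=O)C1=C(O)[C@@H]2[C@H](CC1)[C@]3(CO4)C=CCC[C@]23C4OC
F4 | step 11 | lactol β-diketone | CCCCC(=O)C1=C(O)[C@@H]2[C@H](CC1)[C@]3(CO4)C=CCC[C@]23C4O
F5 | step 7 | (5S)-5-acetoxy-4-(but-3-en-1-yl)furan-2(5H)-one | C=CCCC1=CC(=O)O[C@@H]1OC(C)=O
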